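## Structural features

The target is a stilbenoid trimer made of two trans-2,3-diaryl-2,3-dihydrobenzofurans. Unit 1 is ring A fused to a dihydrofuran that carries a 4-hydroxyphenyl group at C2, ring B at C3, a hydroxyl at C4 and an (E)-4-hydroxystyryl group at C6. Ring B is both the C3 substituent of unit 1 (through C6′) and the benzo ring of unit 2, whose dihydrofuran carries a 2,4-dihydroxyphenyl group at C2′ and a 3,5-dihydroxyphenyl group at C3′; C4′ bears the eighth phenol. The four stereocentres form two adjacent pairs, C2/C3 and C2′/C3′, each trans and all R. The pairs sit para to each other across ring B (C6′ versus C3a′), so neither can direct the other and each needs its own source of absolute configuration. Fragile elements are the eight oxidisable phenols, the electron-rich stilbene, the benzylic aryl ether bonds C2–O1 and especially C2′–O1′ (activated by an ortho/para-dioxygenated aryl group), and the doubly benzylic C3–H and C3′–H. The real difficulty is the C3–C6′ bond, an sp3–sp2 link to a stereogenic carbon flanked by the C2 aryl group and the peri C4 oxygen, together with the need to functionalise ring B exactly between its two oxygens. The key step uses the fact that ring B is a 5-substituted resorcinol: C4′ and C7a′ are meta-related oxygen-bearing carbons, C3a′ lies between them and C6′ carries C3, which is the pattern of a 5-substituted cyclohexane-1,3-dione that can be grown from an enone already attached to C3.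

## Logic of the disconnections

36 ⇒ 35. The eight O–CH3 bonds are cut. Free phenols would not survive the bases, organometallics and carbenes of the route, and methyl is the one ether that is inert to carbene insertion at the C4 oxygen. The gain is an oxidation-stable, non-acidic octaether; the demand is one ether cleavage mild enough for the stilbene and the two benzylic aryl ethers.

35 ⇒ 30 + 33 (through 34). C2′–C3′ and O1′–C2′ are cut, because both bonds meet at C2′, a one-carbon unit that carries the 2,4-dioxygenated aryl group, while O1′/C7a′/C3a′/C3′ form an oxa-diene. This removes a ring and two stereocentres. The forward step needs reagent control of absolute configuration (C2/C3 are too remote to help) and a neutral quinone methide, so one ring B oxygen must stay capped.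

33 ⇒ 31 + 32. The benzylic C–S bond is cut to give two purchasable pieces. The forward step must form a salt of a very easily ionised benzyl group without decomposing it.

30 ⇒ 28 ⇒ 26 + 27. The C3′–S bond is traced to a carbinol C–O bond and then the C3a′–C3′ bond is cut. C3a′ lies between two oxygens and is the most acidic aryl C–H of ring B, so an aryl anion plus an aldehyde is the natural polarity. Ring B becomes a simple 3,5-dioxygenated arene. The forward lithiation must beat attack on the stilbene and deprotonation at C3.

26 ⇒ 25 ⇒ 23 ⇒ 22. No skeletal bond is cut: the acetal and methyl caps are removed and two hydrogens are restored to ring B. A resorcinol monoether is the dehydrogenated form of the vinylogous ester of a cyclohexane-1,3-dione, and the monoether also tells the two oxygens apart. The arene becomes a symmetric dione; the forward dehydrogenation must leave the stilbene and the benzylic C–H bonds alone.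

22 ⇒ 20. The C5′–CO2Me bond is restored, so that the dione appears as a β-keto ester. The forward step is a hydrolysis and decarboxylation that erases one uncontrolled centre.

20 ⇒ 17 + 18 (key step). C5′–C6′ and C3a′–C4′ are cut. The β-diketone is a Claisen retron whose central carbon is a former methyl ketone carbon, and C6′ is the β-carbon of an enone. The whole of ring B disappears and the hindered C3–C6′ bond is reduced to a pre-existing C3–CH= bond. The forward step needs conjugate addition to be faster than γ-deprotonation at C3.

17 ⇒ 14 + 15 (through 16), and 14 ⇒ 13. The enone C=C bond is cut and the alcohol is traced to the ester. The gain is a stable ester as the carrier of C3; the demand is that the α-aryl aldehyde 16 is never isolated or exposed to base.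

13 ⇒ 11 + 12. The C6–vinyl bond is cut so that the stilbene comes from a robust aryl bromide. The forward Heck reaction must be β-selective and must come after the carbene step, since a carbene would attack the alkene.

11 ⇒ 9 (through 10). The C2–C3 bond is cut: C2 is a benzylic ether CH2 five atoms from a carbene carbon. One achiral diazo ester then gives the ring and both stereocentres. The forward step needs catalyst control at C2 and a base equilibration at C3, because the insertion is expected to deliver the cis ester.

9 ⇒ 8 ⇒ 7 ⇒ 6 ⇒ 4. The diazo group, the ester methyl and the nitrile carbon are removed in turn, which is a one-carbon homologation of an aldehyde read backwards. No acid may be used, because of the 4-methoxybenzyl ether.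

4 ⇒ 2 + 3, and 2 ⇒ 1. The two aryl C–O bonds ortho to the formyl group are cut. The aldehyde activates both fluorides and the first substitution deactivates the ring enough to stop cleanly after one.

## Other disconnections considered

Alternative 1: Dearomative conjunctive coupling.
- **Cut:** the two aryl–carbon bonds at C2′ and C3′. Unit 2 is reduced to 6-chloro-4-methoxybenzofuran A1, the 2,4-dimethoxyphenyl pinacol boronate A2 and 3,5-dimethoxyphenyl triflate A3.
- **Forward key step:** A1 is lithiated at C2′ and added to A2. The arylpalladium species formed from A3 under a chiral bisphosphine attacks C3′ of the ate complex, the aryl group shifts from boron to C2′ on the opposite face, and reductive elimination gives boronate A4 with the two aryl groups trans. The C–B bond of A4 would then be exchanged for C–H with retention.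
- **In favour:** three simple achiral pieces, two C–C bonds and both stereocentres of unit 2 from one catalytic event. On step count for unit 2, and on using catalytic instead of stoichiometric chirality, it is better than the chosen plan.
- **Against:** arylation at C3′ takes place next to the peri C4′ methoxy group and the migrating aryl group is ortho-substituted. The tertiary, benzylic, α-oxygenated boronate must be protonated without loss of configuration. A4 offers only a chloride at C6′, so the bond from C6′ to the stereogenic C3 would still have to be made by coupling to a hindered secondary sp3 carbon, or unit 1 would have to be rebuilt outward from that chloride.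
- **Comparison:** structurally it solves unit 2 well but leaves open the junction that the chosen plan obtains by growing ring B from C3. Mechanistically both plans rest on one asymmetric C–C bond formation of limited precedent for these substrates, so they are equals there. In overall step economy it would win only if a stereoretentive C3–C6′ coupling were available.

Alternative 2: Double donor/donor carbene insertion.
- **Cut:** C2–C3 and C2′–C3′ together, back to the bis-hydrazone A5, in which ring B already links the two future C3 carbons as diaryl ketone hydrazones and both ether oxygens carry their benzyl groups.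
- **Forward key step:** MnO2 oxidises both hydrazones of A5 to diazo groups. Rh2(R-PTAD)4 turns each into a donor/donor carbene that inserts into the benzylic ether C–H five atoms away, closing both dihydrofurans to the cis,cis bromide A6. Acid would then equilibrate C2 and C2′ to trans through the benzylic cations, and Heck coupling and demethylation would finish.
- **In favour:** enantioselective insertion of diaryl carbenes into benzylic ethers is an established route to exactly this ring type, so on precedent for closing unit 2 with absolute control it is better than the labelled step of the chosen plan. It makes the C3–C6′ bond at the ketone (sp2) stage, which is as sound an answer to the junction problem as growing ring B. It is also the shortest of the four plans.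
- **Against:** both ketones behind A5 sit on 2,6-dioxygenated rings and should condense with hydrazine reluctantly. Two catalyst-controlled events must both be highly selective or diastereomers accumulate. Diazo groups of different molecules can couple to azines. The C2 cation (4-methoxyphenyl) needs stronger acid for the cis-to-trans equilibration than the much more labile C2′ centre is likely to tolerate.
- **Comparison:** structurally it is more convergent. Mechanistically it concentrates the risk in one double event, whereas the chosen plan sets unit 1 by a single aryldiazoacetate insertion followed by a thermodynamically driven base epimerisation. In step economy it is the better plan if the bis-hydrazone can be made.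

Alternative 3: Diazo dione and stilbene annulation.
- **Cut:** C3′–C3a′ and O1′–C2′, back to the cyclic diazo dione A7 (methyl 4-diazo-3,5-dioxocyclohexane-1-carboxylate) and the (E)-2,4,3′,5′-tetramethoxystilbene A8.
- **Forward key step:** the rhodium carbene from A7 under a chiral dirhodium carboxylate such as Rh2(S-PTTL)4 is attacked by the alkene of A8. The carbene carbon bonds to the alkene carbon bearing the 3,5-dimethoxyphenyl group and a carbonyl oxygen closes on the cation-stabilising 2,4-dimethoxybenzylic carbon, giving the bicyclic ketone A9. Dehydrogenation would aromatise ring B and the ester would become the anchor for unit 1.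
- **In favour:** the polarity of A8 dictates the regiochemistry, the chirality is catalytic, and no aryllithium or quinone methide is needed; on these three points it is better than the chosen plan. It shares the idea of aromatising ring B late, where the two plans are equal.
- **Against:** carbenes flanked by two acyl groups add sluggishly to 1,2-disubstituted stilbenes and their enantiocontrol is usually modest. The benzylic C2′–O bond of A9 is a vinylogous ester linkage and ionises even more easily than an aryl ether. The ester carbon of A9 would have to become C3, so unit 1 and its two stereocentres would be built late, in the presence of the labile unit 2.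
- **Comparison:** structurally it shifts the junction problem to the end instead of solving it first. Mechanistically its key step is no better precedented than the labelled step of the chosen plan. In step economy unit 2 would be shorter, but the whole route would be of similar length.

Key step: step 11

Remarks on the chemistry (assumptions and design points):
- U1 stands for the group (2R,3R)-4-methoxy-2-(4-methoxyphenyl)-6-[(E)-2-(4-methoxyphenyl)ethenyl]-2,3-dihydrobenzofuran-3-yl, with the C2 aryl group and the C3 substituent trans.
- The sense of induction of Rh2(S-PTTL)4 (step 7) is assumed to give 2R; if it is opposite, the mirror-image reagent is used. In step 19 the sulfide enantiomer that furnishes 2′R,3′R is the one used.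
- Isothiocineole is taken as a purchasable reagent.
- The C–H insertion is expected to give the cis ester, so an equilibration to trans is built into step 7.
- C3 of the enone is not immune to base: γ-deprotonation can move the double bond toward ring A and end in an achiral benzofuran. The aldehyde is therefore not isolated, and the Michael stage of step 11 is run with catalytic base before the Claisen stage.
- The quinone methide of step 19 must be neutral, so ring B is aromatised as its monomethyl ether (one oxygen capped, one free) and not as the free resorcinol.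

## Route

Step 1
Reactants: 1 4-bromo-2,6-difluorobenzaldehyde
Product: 2 4-bromo-2-fluoro-6-methoxybenzaldehyde
Conditions: NaOMe (1.05 equiv), MeOH–THF, 0 °C → rt
Reagents that add atoms: sodium methoxide, C[O-].[Na+]
Why: Nucleophilic aromatic substitution of a fluoride ortho to the formyl group; the first methoxy group deactivates the ring so the second fluoride survives, and the para bromide is a far poorer leaving group than fluoride in this mechanism.

Step 2
Reactants: 2 4-bromo-2-fluoro-6-methoxybenzaldehyde; 3 4-methoxybenzyl alcohol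
Product: 4 4-bromo-2-methoxy-6-[(4-methoxybenzyl)oxy]benzaldehyde
Conditions: NaH, DMF, 0 → 50 °C
Reagents that add atoms: none
Why: Second nucleophilic aromatic substitution, by the sodium alkoxide of 3 at the remaining ortho fluoride, which the aldehyde still activates; it installs the ether CH2 that becomes C2 and the aryl group that C2 will carry.

Step 3
Reactants: 4 4-bromo-2-methoxy-6-[(4-methoxybenzyl)oxy]benzaldehyde
Product: 6 2-{4-bromo-2-methoxy-6-[(4-methoxybenzyl)oxy]phenyl}acetonitrile, via N-(1-tosylalkenyl)formamide 5 (not isolated)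
Conditions: TosMIC, t-BuOK, DME, −40 °C; then MeOH, 65 °C
Reagents that add atoms: p-toluenesulfonylmethyl isocyanide, Cc1ccc(S(=O)(=O)C[N+]#[C-])cc1
Why: van Leusen reductive cyanation: the isocyanide anion adds to the aldehyde, the oxazoline opens to formamide 5, and methanolysis removes the formyl group and sulfinate to leave the homologous nitrile; the sequence is basic throughout, which the acid-labile 4-methoxybenzyl ether requires.

Step 4
Reactants: 6 2-{4-bromo-2-methoxy-6-[(4-methoxybenzyl)oxy]phenyl}acetonitrile
Product: 7 2-{4-bromo-2-methoxy-6-[(4-methoxybenzyl)oxy]phenyl}acetic acid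
Conditions: KOH, EtOH–H2O, 90 °C; then HCl to pH 3, 0 °C
Reagents that add atoms: water, O
Why: Alkaline nitrile hydrolysis; the aryl bromide and both ethers are inert to hydroxide, and the brief cold acidification does not cleave the benzyl ether.

Step 5
Reactants: 7 2-{4-bromo-2-methoxy-6-[(4-methoxybenzyl)oxy]phenyl}acetic acid
Product: 8 methyl 2-{4-bromo-2-methoxy-6-[(4-methoxybenzyl)oxy]phenyl}acetate
Conditions: MeI, K2CO3, DMF, rt
Reagents that add atoms: iodomethane, CI
Why: O-Alkylation of the carboxylate (SN2), an acid-free esterification.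

Step 6
Reactants: 8 methyl 2-{4-bromo-2-methoxy-6-[(4-methoxybenzyl)oxy]phenyl}acetate
Product: 9 methyl 2-diazo-2-{4-bromo-2-methoxy-6-[(4-methoxybenzyl)oxy]phenyl}acetate
Conditions: 4-acetamidobenzenesulfonyl azide, DBU, MeCN, 0 °C → rt
Reagents that add atoms: 4-acetamidobenzenesulfonyl azide, CC(=O)Nc1ccc(S(=O)(=O)N=[N+]=[N-])cc1
Why: Regitz diazo transfer to the arylacetate enolate, the standard entry to aryldiazoacetates.

Step 7
Reactants: 9 methyl 2-diazo-2-{4-bromo-2-methoxy-6-[(4-methoxybenzyl)oxy]phenyl}acetate
Product: 11 methyl (2R,3R)-6-bromo-4-methoxy-2-(4-methoxyphenyl)-2,3-dihydrobenzofuran-3-carboxylate, via cis ester 10 (not isolated)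
Conditions: Rh2(S-PTTL)4 (1 mol %), toluene, −60 °C; then NaOMe (0.5 equiv), MeOH–THF, rt
Reagents that add atoms: none
Why: Enantioselective intramolecular 1,5 C–H insertion of the rhodium aryl(ester)carbene into the electron-rich benzylic ether C–H forms C2–C3; the chiral carboxylate ligands set C2 and the insertion is expected to give the cis ester 10. Methoxide then equilibrates C3 through the ester enolate to the more stable trans isomer without touching C2; the methoxy C–H bonds are primary and unactivated and should not compete.

Step 8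
Reactants: 11 methyl (2R,3R)-6-bromo-4-methoxy-2-(4-methoxyphenyl)-2,3-dihydrobenzofuran-3-carboxylate; 12 4-methoxystyrene
Product: 13 methyl (2R,3R)-4-methoxy-2-(4-methoxyphenyl)-6-[(E)-2-(4-methoxyphenyl)ethenyl]-2,3-dihydrobenzofuran-3-carboxylate
Conditions: Pd(OAc)2 (5 mol %), P(o-tol)3 (12 mol %), Et3N, DMF, 100 °C
Reagents that add atoms: none
Why: Heck reaction under neutral phosphine conditions, which favours β-arylation of the styrene and the (E)-stilbene; any enolisation at C3 by the amine only returns the trans ester.

Step 9
Reactants: 13 methyl (2R,3R)-4-methoxy-2-(4-methoxyphenyl)-6-[(E)-2-(4-methoxyphenyl)ethenyl]-2,3-dihydrobenzofuran-3-carboxylate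
Product: 14 [(2R,3S)-4-methoxy-2-(4-methoxyphenyl)-6-[(E)-2-(4-methoxyphenyl)ethenyl]-2,3-dihydrobenzofuran-3-yl]methanol
Conditions: LiAlH4, THF, 0 °C
Reagents that add atoms: none
Why: Hydride reduction of the ester to the primary alcohol; the stilbene and aryl ethers are inert, and the change of descriptor at C3 reflects priorities only (the ring substituents stay trans).

Step 10
Reactants: 14 [(2R,3S)-4-methoxy-2-(4-methoxyphenyl)-6-[(E)-2-(4-methoxyphenyl)ethenyl]-2,3-dihydrobenzofuran-3-yl]methanol; 15 1-(triphenylphosphoranylidene)propan-2-one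
Product: 17 (E)-4-(U1)but-3-en-2-one, via aldehyde 16 (not isolated)
Conditions: Dess–Martin periodinane, NaHCO3, CH2Cl2, 0 °C → rt; then 15, 40 °C
Reagents that add atoms: none
Why: Buffered periodinane oxidation followed in the same flask by Wittig olefination with the stabilised ylide, which gives the (E)-enone; the base-sensitive α-aryl aldehyde 16 is consumed under neutral conditions without being isolated.

Step 11
Reactants: 17 (E)-4-(U1)but-3-en-2-one; 18 dimethyl malonate
Product: 20 methyl 2,4-dioxo-6-(U1)cyclohexane-1-carboxylate, via Michael adduct 19 (not isolated)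
Conditions: 18 (1.5 equiv), NaOMe (0.2 equiv), MeOH–THF, 0 °C → rt; then NaOMe (1.5 equiv), 65 °C; aq. HCl work-up
Reagents that add atoms: none
Why: The sodium enolate of 18 adds 1,4 to the enone at the carbon attached to C3 (the future C6′) to give 19 and so forms C5′–C6′; under stoichiometric methoxide the methyl ketone enolate of 19 attacks one malonate ester carbonyl and expels methoxide, forming C3a′–C4′. The closest known reaction type is the Michael–Claisen synthesis of 5-substituted cyclohexane-1,3-diones from alkylidene acetones and malonate, the classical entry to 5-alkylresorcinols. The ring closes in the 6-(enolendo)-exo-trig mode; the enolate on the internal CH2 could only give a four-membered ring, so the six-membered β-diketone is the only cyclic outlet, and its deprotonation to the vinylogous acid salt pulls every equilibrium forward. The two new ring centres (C6′ and C5′) form without control and are erased by decarboxylation and aromatisation, so nothing needs to control them. The selectivity that matters is conjugate addition against γ-deprotonation at C3, which would move the double bond toward ring A and could end in an achiral benzofuran. It is secured by running the addition cold with catalytic methoxide and excess malonate as proton buffer, so that strong base and heat reach only 19, whose C3–H is no longer vinylogous to a carbonyl. C2 is never acidic, and trans is the thermodynamic arrangement at C2/C3.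

Step 12
Reactants: 20 methyl 2,4-dioxo-6-(U1)cyclohexane-1-carboxylate
Product: 22 5-(U1)cyclohexane-1,3-dione, via β-keto acid 21 (not isolated)
Conditions: NaOH (2 M aq.), MeOH–THF, 70 °C; then HCl to pH 3, 60 °C
Reagents that add atoms: none
Why: Saponification and decarboxylation of the β-keto acid through its six-membered transition state; the step removes the uncontrolled C5′ centre and leaves a dione in which the C6′ carbon is no longer stereogenic.

Step 13
Reactants: 22 5-(U1)cyclohexane-1,3-dione
Product: 23 3-methoxy-5-(U1)cyclohex-2-en-1-one (both C5 epimers)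
Conditions: TMSCHN2, MeOH–toluene, 0 °C → rt
Reagents that add atoms: trimethylsilyldiazomethane, C[Si](C)(C)C=[N+]=[N-]
Why: O-Methylation of the acidic enol by the diazoalkane under neutral conditions; either carbonyl may react because both epimers converge on aromatisation, and this step is what makes the two ring B oxygens different.

Step 14
Reactants: 23 3-methoxy-5-(U1)cyclohex-2-en-1-one
Product: 25 3-methoxy-5-(U1)phenol, via cross-conjugated dienone 24 (not isolated)
Conditions: LiN(i-Pr)2 (1.2 equiv), THF, −78 °C; then PhS(Cl)=N-t-Bu (1.3 equiv), −78 °C → rt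
Reagents that add atoms: none
Why: Enolate dehydrogenation: kinetic α′-deprotonation of the vinylogous ester, sulfur transfer from N-tert-butylbenzenesulfinimidoyl chloride and syn-elimination give dienone 24, which tautomerises to the phenol; no oxidant that attacks stilbenes or benzylic C–H bonds is involved.

Step 15
Reactants: 25 3-methoxy-5-(U1)phenol
Product: 26 1-methoxy-3-(methoxymethoxy)-5-(U1)benzene
Conditions: MOMCl, i-Pr2NEt, CH2Cl2, 0 °C → rt
Reagents that add atoms: chloromethyl methyl ether, COCCl
Why: Phenol alkylation to the methoxymethyl ether, which protects the acidic OH and is a strong director for the next metalation.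

Step 16
Reactants: 26 1-methoxy-3-(methoxymethoxy)-5-(U1)benzene; 27 3,5-dimethoxybenzaldehyde
Product: 28 (3,5-dimethoxyphenyl)[2-methoxy-6-(methoxymethoxy)-4-(U1)phenyl]methanol (carbinol epimers)
Conditions: n-BuLi (1.3 equiv), Et2O–toluene, 0 °C; then 27, −78 °C → rt; aq. NH4Cl
Reagents that add atoms: none
Why: Directed ortho-metalation at C3a′, the position flanked by the acetal and methoxy oxygens, followed by addition to the aldehyde forms C3a′–C3′; ether–toluene without amine additive is chosen because stilbenes are carbolithiated far more slowly there than in THF, and the carbinol centre is irrelevant because it becomes sp2 in step 19.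

Step 17
Reactants: 28 (3,5-dimethoxyphenyl)[2-methoxy-6-(methoxymethoxy)-4-(U1)phenyl]methanol
Product: 30 2-[(3,5-dimethoxyphenyl)(4-methylphenylsulfonyl)methyl]-3-methoxy-5-(U1)phenol (sulfone epimers), via MOM-protected sulfone 29 (not isolated)
Conditions: p-TolSO2Na (5 equiv), HCl, MeOH–THF, 45 °C
Reagents that add atoms: sodium p-toluenesulfinate, Cc1ccc(S(=O)[O-])cc1.[Na+]
Why: Acid ionises the electron-rich benzhydrol and sulfinic acid traps the cation at sulfur (SN1) to give a bench-stable sulfone; the same acid then cleaves the acetal by methanolysis, leaving a 2-(sulfonylmethyl)phenol, a known base-triggered quinone methide precursor.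

Step 18
Reactants: 31 2,4-dimethoxybenzyl alcohol; 32 isothiocineole
Product: 33 6-(2,4-dimethoxybenzyl)-4,7,7-trimethyl-6-thiabicyclo[3.2.1]octan-6-ium tetrafluoroborate
Conditions: HBF4·OEt2 (1.0 equiv), CH2Cl2, 0 °C → rt; precipitation with Et2O
Reagents that add atoms: tetrafluoroboric acid, [H+].F[B-](F)(F)F
Why: S-Alkylation of the sulfide by the benzylic cation generated from the alcohol with a non-nucleophilic acid, the usual route to benzylic sulfonium salts of electron-rich arenes; the salt is used at once.

Step 19
Reactants: 30 2-[(3,5-dimethoxyphenyl)(4-methylphenylsulfonyl)methyl]-3-methoxy-5-(U1)phenol; 33 6-(2,4-dimethoxybenzyl)-4,7,7-trimethyl-6-thiabicyclo[3.2.1]octan-6-ium tetrafluoroborate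
Product: 35 (2R,3R)-2-(2,4-dimethoxyphenyl)-3-(3,5-dimethoxyphenyl)-4-methoxy-6-(U1)-2,3-dihydrobenzofuran, via o-quinone methide 34 (not isolated)
Conditions: Cs2CO3 (3 equiv), 33 (1.5 equiv, the one enantiomer that gives 35), MeCN–CH2Cl2, −20 °C → rt
Reagents that add atoms: none
Why: Proposed new method: Cs2CO3 releases the neutral o-quinone methide 34 from 30 by loss of sulfinate and deprotonates 33 to the benzylic sulfonium ylide; conjugate addition of the ylide to the exocyclic carbon (C3′) forms C2′–C3′ and the phenoxide then displaces the sulfide at C2′ (5-exo-tet) to close the ring. The closest known reaction types are the racemic [4+1] annulation of sulfur ylides with quinone methides released from 2-(sulfonylmethyl)phenols and the asymmetric epoxidation, aziridination and cyclopropanation with benzylic ylides of this sulfide. The bicyclic sulfide fixes the ylide conformation and shields one face, which should set C3′ in the addition; C2′ follows as the trans centre because the 2,4-dimethoxybenzylic C–S bond ionises easily and closure is thermodynamically directed.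

Step 20
Reactants: 35 (2R,3R)-2-(2,4-dimethoxyphenyl)-3-(3,5-dimethoxyphenyl)-4-methoxy-6-(U1)-2,3-dihydrobenzofuran
Product: 36 (2R,3R)-2-(2,4-dihydroxyphenyl)-3-(3,5-dihydroxyphenyl)-6-[(2R,3R)-4-hydroxy-2-(4-hydroxyphenyl)-6-[(E)-2-(4-hydroxyphenyl)ethenyl]-2,3-dihydrobenzofuran-3-yl]-2,3-dihydrobenzofuran-4-ol
Conditions: BBr3 (20 equiv), CH2Cl2, −78 → 0 °C; then MeOH–H2O, 0 °C
Reagents that add atoms: none
Why: Lewis-acid cleavage of all eight aryl methyl ethers, the usual last step for permethylated stilbene oligomers; if a benzylic C–O bond ionises reversibly at C2 or C2′, reclosure should return the trans rings because C3 and C3′ are not affected.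

## Compound list

1 | 4-bromo-2,6-difluorobenzaldehyde | O=Cc1c(F)cc(Br)cc1F | starting material
2 | 4-bromo-2-fluoro-6-methoxybenzaldehyde | COc1cc(Br)cc(F)c1C=O | intermediate
3 | 4-methoxybenzyl alcohol | COc1ccc(CO)cc1 | starting material
4 | 4-bromo-2-methoxy-6-[(4-methoxybenzyl)oxy]benzaldehyde | COc1ccc(COc2cc(Br)cc(OC)c2C=O)cc1 | intermediate
5 | N-[2-{4-bromo-2-methoxy-6-[(4-methoxybenzyl)oxy]phenyl}-1-(4-methylphenylsulfonyl)ethenyl]formamide (alkene geometry not assigned) | COc1ccc(COc2cc(Br)cc(OC)c2C=C(NC=O)S(=O)(=O)c2ccc(C)cc2)cc1 | intermediate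
6 | 2-{4-bromo-2-methoxy-6-[(4-methoxybenzyl)oxy]phenyl}acetonitrile | COc1ccc(COc2cc(Br)cc(OC)c2CC#N)cc1 | intermediate
7 | 2-{4-bromo-2-methoxy-6-[(4-methoxybenzyl)oxy]phenyl}acetic acid | COc1ccc(COc2cc(Br)cc(OC)c2CC(=O)O)cc1 | intermediate
8 | methyl 2-{4-bromo-2-methoxy-6-[(4-methoxybenzyl)oxy]phenyl}acetate | COc1ccc(COc2cc(Br)cc(OC)c2CC(=O)OC)cc1 | intermediate
9 | methyl 2-diazo-2-{4-bromo-2-methoxy-6-[(4-methoxybenzyl)oxy]phenyl}acetate | COc1ccc(COc2cc(Br)cc(OC)c2C(=[N+]=[N-])C(=O)OC)cc1 | intermediate
10 | methyl (2R,3S)-6-bromo-4-methoxy-2-(4-methoxyphenyl)-2,3-dihydrobenzofuran-3-carboxylate (cis) | Brc1cc(OC)c2c(c1)O[C@@H](c1ccc(OC)cc1)[C@H]2C(=O)OC | intermediate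
11 | methyl (2R,3R)-6-bromo-4-methoxy-2-(4-methoxyphenyl)-2,3-dihydrobenzofuran-3-carboxylate (trans) | Brc1cc(OC)c2c(c1)O[C@@H](c1ccc(OC)cc1)[C@@H]2C(=O)OC | intermediate
12 | 4-methoxystyrene | C=Cc1ccc(OC)cc1 | starting material
13 | methyl (2R,3R)-4-methoxy-2-(4-methoxyphenyl)-6-[(E)-2-(4-methoxyphenyl)ethenyl]-2,3-dihydrobenzofuran-3-carboxylate | COc1ccc(/C=C/c2cc(OC)c3c(c2)O[C@@H](c2ccc(OC)cc2)[C@@H]3C(=O)OC)cc1 | intermediate
14 | [(2R,3S)-4-methoxy-2-(4-methoxyphenyl)-6-[(E)-2-(4-methoxyphenyl)ethenyl]-2,3-dihydrobenzofuran-3-yl]methanol (trans) | COc1ccc(/C=C/c2cc(OC)c3c(c2)O[C@@H](c2ccc(OC)cc2)[C@@H]3CO)cc1 | intermediate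
15 | 1-(triphenylphosphoranylidene)propan-2-one | CC(=O)C=P(c1ccccc1)(c1ccccc1)c1ccccc1 | starting material
16 | (2R,3R)-4-methoxy-2-(4-methoxyphenyl)-6-[(E)-2-(4-methoxyphenyl)ethenyl]-2,3-dihydrobenzofuran-3-carbaldehyde | COc1ccc(/C=C/c2cc(OC)c3c(c2)O[C@@H](c2ccc(OC)cc2)[C@@H]3C=O)cc1 | intermediate
17 | (E)-4-(U1)but-3-en-2-one | COc1ccc(/C=C/c2cc(OC)c3c(c2)O[C@@H](c2ccc(OC)cc2)[C@@H]3/C=C/C(C)=O)cc1 | intermediate
18 | dimethyl malonate | COC(=O)CC(=O)OC | starting material
19 | dimethyl 2-[3-oxo-1-(U1)butyl]malonate (new centre not assigned) | COc1ccc(/C=C/c2cc(OC)c3c(c2)O[C@@H](c2ccc(OC)cc2)[C@@H]3C(CC(C)=O)C(C(=O)OC)C(=O)OC)cc1 | intermediate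
20 | methyl 2,4-dioxo-6-(U1)cyclohexane-1-carboxylate (ring centres not assigned) | COc1ccc(/C=C/c2cc(OC)c3c(c2)O[C@@H](c2ccc(OC)cc2)[C@@H]3C2CC(=O)CC(=O)C2C(=O)OC)cc1 | intermediate
21 | 2,4-dioxo-6-(U1)cyclohexane-1-carboxylic acid | COc1ccc(/C=C/c2cc(OC)c3c(c2)O[C@@H](c2ccc(OC)cc2)[C@@H]3C2CC(=O)CC(=O)C2C(=O)O)cc1 | intermediate
22 | 5-(U1)cyclohexane-1,3-dione | COc1ccc(/C=C/c2cc(OC)c3c(c2)O[C@@H](c2ccc(OC)cc2)[C@@H]3C2CC(=O)CC(=O)C2)cc1 | intermediate
23 | 3-methoxy-5-(U1)cyclohex-2-en-1-one (both C5 epimers) | COc1ccc(/C=C/c2cc(OC)c3c(c2)O[C@@H](c2ccc(OC)cc2)[C@@H]3C2CC(=O)C=C(OC)C2)cc1 | intermediate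
24 | 3-methoxy-5-(U1)cyclohexa-2,5-dien-1-one | COc1ccc(/C=C/c2cc(OC)c3c(c2)O[C@@H](c2ccc(OC)cc2)[C@@H]3C2=CC(=O)C=C(OC)C2)cc1 | intermediate
25 | 3-methoxy-5-(U1)phenol | COc1ccc(/C=C/c2cc(OC)c3c(c2)O[C@@H](c2ccc(OC)cc2)[C@@H]3c2cc(O)cc(OC)c2)cc1 | intermediate
26 | 1-methoxy-3-(methoxymethoxy)-5-(U1)benzene | COc1ccc(/C=C/c2cc(OC)c3c(c2)O[C@@H](c2ccc(OC)cc2)[C@@H]3c2cc(OCOC)cc(OC)c2)cc1 | intermediate
27 | 3,5-dimethoxybenzaldehyde | COc1cc(OC)cc(C=O)c1 | starting material
28 | (3,5-dimethoxyphenyl)[2-methoxy-6-(methoxymethoxy)-4-(U1)phenyl]methanol (carbinol epimers) | COc1ccc(/C=C/c2cc(OC)c3c(c2)O[C@@H](c2ccc(OC)cc2)[C@@H]3c2cc(OCOC)c(C(O)c3cc(OC)cc(OC)c3)c(OC)c2)cc1 | intermediate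
29 | 1-[(3,5-dimethoxyphenyl)(4-methylphenylsulfonyl)methyl]-2-methoxy-6-(methoxymethoxy)-4-(U1)benzene | COc1ccc(/C=C/c2cc(OC)c3c(c2)O[C@@H](c2ccc(OC)cc2)[C@@H]3c2cc(OCOC)c(C(c3cc(OC)cc(OC)c3)S(=O)(=O)c3ccc(C)cc3)c(OC)c2)cc1 | intermediate
30 | 2-[(3,5-dimethoxyphenyl)(4-methylphenylsulfonyl)methyl]-3-methoxy-5-(U1)phenol (sulfone epimers) | COc1ccc(/C=C/c2cc(OC)c3c(c2)O[C@@H](c2ccc(OC)cc2)[C@@H]3c2cc(O)c(C(c3cc(OC)cc(OC)c3)S(=O)(=O)c3ccc(C)cc3)c(OC)c2)cc1 | intermediate
31 | 2,4-dimethoxybenzyl alcohol | COc1ccc(CO)c(OC)c1 | starting material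
32 | isothiocineole, i.e. 4,7,7-trimethyl-6-thiabicyclo[3.2.1]octane (one enantiomer, stereochemistry not shown here or in 33) | CC1CCC2CC1SC2(C)C | starting material
33 | 6-(2,4-dimethoxybenzyl)-4,7,7-trimethyl-6-thiabicyclo[3.2.1]octan-6-ium tetrafluoroborate (one sulfonium diastereomer) | CC1CCC2CC1[S+](Cc1ccc(OC)cc1OC)C2(C)C.F[B-](F)(F)F | intermediate
34 | 6-[(3,5-dimethoxyphenyl)methylidene]-5-methoxy-3-(U1)cyclohexa-2,4-dien-1-one (alkene geometry not assigned) | COc1ccc(/C=C/c2cc(OC)c3c(c2)O[C@@H](c2ccc(OC)cc2)[C@@H]3C2=CC(=O)C(=Cc3cc(OC)cc(OC)c3)C(OC)=C2)cc1 | intermediate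
35 | (2R,3R)-2-(2,4-dimethoxyphenyl)-3-(3,5-dimethoxyphenyl)-4-methoxy-6-(U1)-2,3-dihydrobenzofuran (octamethyl ether of the target) | COc1ccc(/C=C/c2cc(OC)c3c(c2)O[C@@H](c2ccc(OC)cc2)[C@@H]3c2cc(OC)c3c(c2)O[C@@H](c2ccc(OC)cc2OC)[C@@H]3c2cc(OC)cc(OC)c2)cc1 | intermediate
36 | (2R,3R)-2-(2,4-dihydroxyphenyl)-3-(3,5-dihydroxyphenyl)-6-[(2R,3R)-4-hydroxy-2-(4-hydroxyphenyl)-6-[(E)-2-(4-hydroxyphenyl)ethenyl]-2,3-dihydrobenzofuran-3-yl]-2,3-dihydrobenzofuran-4-ol | Oc1ccc(/C=C/c2cc(O)c3c(c2)O[C@@H](c2ccc(O)cc2)[C@@H]3c2cc(O)c3c(c2)O[C@@H](c2ccc(O)cc2O)[C@@H]3c2cc(O)cc(O)c2)cc1 | target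

## Step count and least certain steps

Total step count: 20. Longest linear sequence: 19 (steps 1 to 17, 19 and 20); step 18 is a one-step branch.

**Step 19 (labelled step).** The most likely failure is poor facial discrimination when the bulky ylide adds to the short-lived quinone methide, which would give the (2′S,3′S) ring alongside the wanted one. Solvolysis of the very easily ionised 2,4-dimethoxybenzylsulfonium salt and dimerisation of the quinone methide could also outrun the annulation. The fallback uses a known reaction class, the enantioselective insertion of a diaryl carbene into a benzylic ether C–H bond. It sets out from 28 and returns at 35.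
- 28 is oxidised with MnO2 to the diaryl ketone F1.
- HCl in MeOH removes the acetal to give the hydroxy ketone F2.
- Mitsunobu etherification with 31 gives the 2,4-dimethoxybenzyl ether F3.
- Hydrazine hydrate with acetic acid in hot ethanol gives the hydrazone F4.
- MnO2 oxidises F4 to the diazo compound F5, which is not isolated. Rh2(R-PTAD)4 (or its mirror image) induces 1,5-insertion to the cis dihydrobenzofuran F6, with C3′ as required and C2′ epimeric.
- Catalytic CF3CO2H in CH2Cl2 at 0 °C equilibrates C2′ through the benzylic cation to the trans ring, which is 35.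

**Step 11 (key step).** The most likely failure is base-mediated γ-deprotonation of 17 at C3 outrunning a conjugate addition that is slowed by the crowded β-carbon. The double bond would then migrate into conjugation with ring A and the ring would aromatise to a benzofuran, losing C2 and C3. Incomplete Claisen closure is a second possibility. The fallback inverts the roles of the two partners and sets out from 14 and returns at 20. One-pot oxidation and Wittig olefination of 14 with methyl (triphenylphosphoranylidene)acetate gives the enoate F7, whose γ-hydrogen is less acidic than that of the enone. Methyl acetoacetate and NaOMe in MeOH then add to F7 to give the acetoacetate adduct F8, whose methyl ketone enolate closes onto the side-chain ester to give the same β-keto ester 20.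

**Step 16.** The most likely failure is addition of n-BuLi across the stilbene, or deprotonation of the doubly benzylic C3–H followed by β-elimination of the phenoxide and opening of unit 1, in competition with ortho-metalation. The fallback replaces deprotonation by halogen–magnesium exchange on an iodide placed regiospecifically at the dione stage. It sets out from 22 and returns at 28.
- I2 and NaHCO3 in aqueous THF at 0 °C iodinate the enol carbon of 22 to the iodo dione F9.
- TMSCHN2 gives the iodo vinylogous ester F10.
- The conditions of step 14 dehydrogenate F10 through the iodo dienone F11 to the iodophenol F12.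
- MOMCl and i-Pr2NEt give the iodo acetal F13.
- Exchange of F13 with i-PrMgCl·LiCl at −20 °C, which does not add to stilbenes, and addition to 27 give 28.

**Step 20.** The most likely failure is Lewis-acid ionisation of the C2′–O1′ bond followed by intermolecular capture of the cation, cationic oligomerisation of the stilbene, or incomplete cleavage of some of the eight ethers. The fallback changes the mechanism to nucleophilic dealkylation under basic conditions and sets out from 35 and returns at 36. 35 is heated with NaSEt in DMF at 130 °C, with partly cleaved material resubmitted. The crude polyphenol is acetylated with Ac2O and pyridine to the octaacetate F14, which can be purified on silica. K2CO3 in MeOH at 0 °C then releases 36 in a mild final step.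

**Step 7.** The most likely failure is erosion of enantioselectivity, because the second ortho substituent twists the carbene out of the aryl plane and changes how the catalyst pocket reads it; carbene dimerisation is a second possibility. The fallback uses auxiliary-controlled insertion, a known approach to trans-2-aryl-2,3-dihydrobenzofuran-3-carboxylates, and sets out from 7 and returns at 11.
- 7 is esterified (DCC, DMAP) with 2-hydroxy-1-(pyrrolidin-1-yl)propan-1-one (enantiomer as required for the 2R,3R ring) to the lactamide ester F15.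
- Diazo transfer as in step 6 gives the diazo ester F16.
- The Rh2(DOSP)4 enantiomer in the matched pairing with the auxiliary gives the trans dihydrobenzofuran ester F17; the diastereomers are separable.
- NaOMe in MeOH transesterifies F17 to 11 and keeps C3 trans.

## Further compounds

F1 | step 19 | (3,5-dimethoxyphenyl)[2-methoxy-6-(methoxymethoxy)-4-(U1)phenyl]methanone | COc1ccc(/C=C/c2cc(OC)c3c(c2)O[C@@H](c2ccc(OC)cc2)[C@@H]3c2cc(OCOC)c(C(=O)c3cc(OC)cc(OC)c3)c(OC)c2)cc1
F2 | step 19 | (3,5-dimethoxyphenyl)[2-hydroxy-6-methoxy-4-(U1)phenyl]methanone | COc1ccc(/C=C/c2cc(OC)c3c(c2)O[C@@H](c2ccc(OC)cc2)[C@@H]3c2cc(O)c(C(=O)c3cc(OC)cc(OC)c3)c(OC)c2)cc1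
F3 | step 19 | {2-[(2,4-dimethoxybenzyl)oxy]-6-methoxy-4-(U1)phenyl}(3,5-dimethoxyphenyl)methanone | COc1ccc(/C=C/c2cc(OC)c3c(c2)O[C@@H](c2ccc(OC)cc2)[C@@H]3c2cc(OCc3ccc(OC)cc3OC)c(C(=O)c3cc(OC)cc(OC)c3)c(OC)c2)cc1
F4 | step 19 | hydrazone of {2-[(2,4-dimethoxybenzyl)oxy]-6-methoxy-4-(U1)phenyl}(3,5-dimethoxyphenyl)methanone | COc1ccc(/C=C/c2cc(OC)c3c(c2)O[C@@H](c2ccc(OC)cc2)[C@@H]3c2cc(OCc3ccc(OC)cc3OC)c(C(=NN)c3cc(OC)cc(OC)c3)c(OC)c2)cc1
F5 | step 19 | 2-[diazo(3,5-dimethoxyphenyl)methyl]-1-[(2,4-dimethoxybenzyl)oxy]-3-methoxy-5-(U1)benzene | COc1ccc(/C=C/c2cc(OC)c3c(c2)O[C@@H](c2ccc(OC)cc2)[C@@H]3c2cc(OCc3ccc(OC)cc3OC)c(C(=[N+]=[N-])c3cc(OC)cc(OC)c3)c(OC)c2)cc1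
F6 | step 19 | (2S,3R)-2-(2,4-dimethoxyphenyl)-3-(3,5-dimethoxyphenyl)-4-methoxy-6-(U1)-2,3-dihydrobenzofuran (cis) | COc1ccc(/C=C/c2cc(OC)c3c(c2)O[C@@H](c2ccc(OC)cc2)[C@@H]3c2cc(OC)c3c(c2)O[C@H](c2ccc(OC)cc2OC)[C@@H]3c2cc(OC)cc(OC)c2)cc1
F7 | step 11 | methyl (E)-3-(U1)prop-2-enoate | COc1ccc(/C=C/c2cc(OC)c3c(c2)O[C@@H](c2ccc(OC)cc2)[C@@H]3/C=C/C(=O)OC)cc1
F8 | step 11 | dimethyl 2-acetyl-3-(U1)pentanedioate (new centres not assigned) | COc1ccc(/C=C/c2cc(OC)c3c(c2)O[C@@H](c2ccc(OC)cc2)[C@@H]3C(CC(=O)OC)C(C(C)=O)C(=O)OC)cc1
F9 | step 16 | 2-iodo-5-(U1)cyclohexane-1,3-dione | COc1ccc(/C=C/c2cc(OC)c3c(c2)O[C@@H](c2ccc(OC)cc2)[C@@H]3C2CC(=O)C(I)C(=O)C2)cc1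
F10 | step 16 | 2-iodo-3-methoxy-5-(U1)cyclohex-2-en-1-one (both C5 epimers) | COc1ccc(/C=C/c2cc(OC)c3c(c2)O[C@@H](c2ccc(OC)cc2)[C@@H]3C2CC(=O)C(I)=C(OC)C2)cc1
F11 | step 16 | 2-iodo-3-methoxy-5-(U1)cyclohexa-2,5-dien-1-one | COc1ccc(/C=C/c2cc(OC)c3c(c2)O[C@@H](c2ccc(OC)cc2)[C@@H]3C2=CC(=O)C(I)=C(OC)C2)cc1
F12 | step 16 | 2-iodo-3-methoxy-5-(U1)phenol | COc1ccc(/C=C/c2cc(OC)c3c(c2)O[C@@H](c2ccc(OC)cc2)[C@@H]3c2cc(O)c(I)c(OC)c2)cc1
F13 | step 16 | 2-iodo-1-methoxy-3-(methoxymethoxy)-5-(U1)benzene | COc1ccc(/C=C/c2cc(OC)c3c(c2)O[C@@H](c2ccc(OC)cc2)[C@@H]3c2cc(OCOC)c(I)c(OC)c2)cc1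
F14 | step 20 | octaacetate of 36 | CC(=O)Oc1ccc(/C=C/c2cc(OC(C)=O)c3c(c2)O[C@@H](c2ccc(OC(C)=O)cc2)[C@@H]3c2cc(OC(C)=O)c3c(c2)O[C@@H](c2ccc(OC(C)=O)cc2OC(C)=O)[C@@H]3c2cc(OC(C)=O)cc(OC(C)=O)c2)cc1
F15 | step 7 | 1-oxo-1-(pyrrolidin-1-yl)propan-2-yl 2-{4-bromo-2-methoxy-6-[(4-methoxybenzyl)oxy]phenyl}acetate (one enantiomer, auxiliary configuration not shown in F15 to F17) | COc1ccc(COc2cc(Br)cc(OC)c2CC(=O)OC(C)C(=O)N2CCCC2)cc1
F16 | step 7 | 1-oxo-1-(pyrrolidin-1-yl)propan-2-yl 2-diazo-2-{4-bromo-2-methoxy-6-[(4-methoxybenzyl)oxy]phenyl}acetate | COc1ccc(COc2cc(Br)cc(OC)c2C(=[N+]=[N-])C(=O)OC(C)C(=O)N2CCCC2)cc1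
F17 | step 7 | 1-oxo-1-(pyrrolidin-1-yl)propan-2-yl (2R,3R)-6-bromo-4-methoxy-2-(4-methoxyphenyl)-2,3-dihydrobenzofuran-3-carboxylate | Brc1cc(OC)c2c(c1)O[C@@H](c1ccc(OC)cc1)[C@@H]2C(=O)OC(C)C(=O)N1CCCC1
A1 | alternative 1 | 6-chloro-4-methoxybenzofuran | COc1cc(Cl)cc2occc12
A2 | alternative 1 | 2-(2,4-dimethoxyphenyl)-4,4,5,5-tetramethyl-1,3,2-dioxaborolane | COc1ccc(B2OC(C)(C)C(C)(C)O2)c(OC)c1
A3 | alternative 1 | 3,5-dimethoxyphenyl trifluoromethanesulfonate | COc1cc(OC)cc(OS(=O)(=O)C(F)(F)F)c1
A4 | alternative 1 | 2-[(2R,3R)-6-chloro-2-(2,4-dimethoxyphenyl)-3-(3,5-dimethoxyphenyl)-4-methoxy-2,3-dihydrobenzofuran-2-yl]-4,4,5,5-tetramethyl-1,3,2-dioxaborolane (aryl groups trans) | Clc1cc(OC)c2c(c1)O[C@@](B1OC(C)(C)C(C)(C)O1)(c1ccc(OC)cc1OC)[C@@H]2c1cc(OC)cc(OC)c1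
A5 | alternative 2 | bis-hydrazone of [4-bromo-2-methoxy-6-(4-methoxybenzyloxy)phenyl]{4-(3,5-dimethoxybenzoyl)-3-[(2,4-dimethoxybenzyl)oxy]-5-methoxyphenyl}methanone | NN=C(c1c(OC)cc(Br)cc1OCc1ccc(OC)cc1)c1cc(OC)c(C(=NN)c2cc(OC)cc(OC)c2)c(OCc2ccc(OC)cc2OC)c1
A6 | alternative 2 | (2S,3R)-6-[(2S,3R)-6-bromo-4-methoxy-2-(4-methoxyphenyl)-2,3-dihydrobenzofuran-3-yl]-2-(2,4-dimethoxyphenyl)-3-(3,5-dimethoxyphenyl)-4-methoxy-2,3-dihydrobenzofuran (cis,cis) | Brc1cc(OC)c2c(c1)O[C@H](c1ccc(OC)cc1)[C@@H]2c1cc(OC)c2c(c1)O[C@H](c1ccc(OC)cc1OC)[C@@H]2c1cc(OC)cc(OC)c1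
A7 | alternative 3 | methyl 4-diazo-3,5-dioxocyclohexane-1-carboxylate | COC(=O)C1CC(=O)C(=[N+]=[N-])C(=O)C1
A8 | alternative 3 | (E)-1-[2-(3,5-dimethoxyphenyl)ethenyl]-2,4-dimethoxybenzene | COc1ccc(/C=C/c2cc(OC)cc(OC)c2)c(OC)c1
A9 | alternative 3 | methyl (2R,3R)-2-(2,4-dimethoxyphenyl)-3-(3,5-dimethoxyphenyl)-4-oxo-2,3,4,5,6,7-hexahydrobenzofuran-6-carboxylate (trans, C6 epimers) | COC(=O)C1CC(=O)C2=C(C1)O[C@@H](c1ccc(OC)cc1OC)[C@@H]2c1cc(OC)cc(OC)c1
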